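The route rests on disconnecting both bonds at the ketone carbon: C1 of ring A to C=O, and C=O to the CH2 of the 2-phenylethyl chain. One palladium-catalysed operation joins an aryl iodide, carbon monoxide and a B-alkyl-9-BBN to give the alkyl aryl ketone. The feature exploited is that C1 of ring A, ortho to the C2 oxygen and para to the C4 oxygen, can be marked by iodine at the aldehyde stage while C2–OH is a chelated phenol and C4–O a benzyl ether, so the carbonyl enters there and the doubly benzylic C7 never meets a Friedel–Crafts acylation. The precursor is 1-(benzyloxy)-2-[2-(benzyloxy)benzyl]-4-iodo-3-methoxybenzene.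

Key step: step 7

Remark on the chemistry: ring A is numbered C1 (acyl), C2 (OMe), C3 (carrying the C7 methylene to ring C, the 2-hydroxyphenyl ring), C4 (OH), C5 and C6 (H); iodine is introduced while the C2 oxygen is a free chelated hydroxyl and the C4 oxygen is already a benzyl ether, because with C4–OH free and C2–OMe in place the unhindered C5 position (ortho to OH, para to OMe) would be expected to compete with C1.

Step 1
Reactants: 1 2,6-dihydroxybenzaldehyde
Product: 2 2-(benzyloxy)-6-hydroxybenzaldehyde
Conditions: BnBr (1.0 equiv), NaHCO3 (1.2 equiv), DMF, 50 °C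
Reagents that add atoms: benzyl bromide, BrCc1ccccc1
Why: Williamson ether synthesis in which the weak base ionises one hydroxyl only, and in the mono-ether the remaining hydroxyl is held by a hydrogen bond to the formyl oxygen and is a much poorer nucleophile, so alkylation should stop at the mono-benzyl ether.

Step 2
Reactants: 2 2-(benzyloxy)-6-hydroxybenzaldehyde
Product: 3 6-(benzyloxy)-2-hydroxy-3-iodobenzaldehyde
Conditions: [BnNMe3][ICl2] (1.05 equiv), NaHCO3, CH2Cl2–MeOH, 20 °C
Reagents that add atoms: benzyltrimethylammonium dichloroiodate, C[N+](C)(C)Cc1ccccc1.Cl[I-]Cl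
Why: Electrophilic aromatic iodination in which the carbon that becomes C1 of ring A is ortho to the chelated hydroxyl and para to the benzyloxy group, while the only other activated CH is ortho to the benzyloxy group whose CH2Ph is turned toward it by the neighbouring formyl group, so electronic and steric effects should both direct iodine to C1, as is usual for hydrogen-bonded 2-hydroxy-6-alkoxyaryl carbonyl compounds.

Step 3
Reactants: 3 6-(benzyloxy)-2-hydroxy-3-iodobenzaldehyde
Product: 4 6-(benzyloxy)-3-iodo-2-methoxybenzaldehyde
Conditions: MeI (1.5 equiv), K2CO3, DMF, 40 °C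
Reagents that add atoms: iodomethane, CI
Why: Williamson O-methylation of the phenoxide with a small electrophile in a dipolar aprotic solvent should overcome the hydrogen bond and the two flanking substituents, and no other acidic site is present.

Step 4
Reactants: 4 6-(benzyloxy)-3-iodo-2-methoxybenzaldehyde; 5 1-(benzyloxy)-2-bromobenzene
Product: 7 rac-[6-(benzyloxy)-3-iodo-2-methoxyphenyl][2-(benzyloxy)phenyl]methanol, via [2-(benzyloxy)phenyl]magnesium bromide 6 (not isolated)
Conditions: 5, Mg, THF, reflux; then 4, THF, −78 to 0 °C; aq. NH4Cl
Reagents that add atoms: none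
Why: Grignard addition of an arylmagnesium bromide to an aromatic aldehyde is fast at low temperature, where exchange of magnesium with the aryl iodide is negligible; the carbinol stereocentre forms as a racemate and is erased in step 5.

Step 5
Reactants: 7 rac-[6-(benzyloxy)-3-iodo-2-methoxyphenyl][2-(benzyloxy)phenyl]methanol
Product: 8 1-(benzyloxy)-2-[2-(benzyloxy)benzyl]-4-iodo-3-methoxybenzene
Conditions: Et3SiH (3 equiv), CF3CO2H (5 equiv), CH2Cl2, 0 °C
Reagents that add atoms: none
Why: Ionic hydrogenation, in which the acid ionises the carbinol to a benzhydryl cation stabilised by three ortho alkoxy groups and the silane delivers hydride to it, while benzyl ethers, the methyl ether and the aryl iodide are inert under these conditions at 0 °C.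

Step 6
Reactants: 9 styrene; 10 9-borabicyclo[3.3.1]nonane (9-BBN, as its dimer or a 0.5 M THF solution)
Product: 11 9-(2-phenylethyl)-9-borabicyclo[3.3.1]nonane
Conditions: THF, 0 to 25 °C, argon, styrene in slight excess; solution used directly in step 7
Reagents that add atoms: none
Why: Hydroboration of a terminal alkene with 9-BBN places boron on the terminal carbon with very high anti-Markovnikov selectivity, and the slight excess of styrene leaves no B–H to interfere later.

Step 7
Reactants: 8 1-(benzyloxy)-2-[2-(benzyloxy)benzyl]-4-iodo-3-methoxybenzene; 11 9-(2-phenylethyl)-9-borabicyclo[3.3.1]nonane; 12 carbon monoxide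
Product: 13 1-{4-(benzyloxy)-3-[2-(benzyloxy)benzyl]-2-methoxyphenyl}-3-phenylpropan-1-one
Conditions: 11 (1.5 equiv, THF solution), Pd(PPh3)4 (5 mol %), K3PO4 (3 equiv), CO (1 atm, balloon), THF–1,4-dioxane, 25 to 50 °C
Reagents that add atoms: none
Why: Three-component carbonylative Suzuki–Miyaura coupling: zerovalent palladium inserts into the C1–I bond of ring A, the resulting arylpalladium iodide takes up CO to give an aroylpalladium species, the borate formed from the B-alkyl-9-BBN and phosphate transfers its primary 2-phenylethyl group (the bicyclic 9-BBN framework does not migrate), and reductive elimination releases the ketone and regenerates zerovalent palladium. The closest known reaction type is the palladium-catalysed carbonylative cross-coupling of aryl iodides with B-alkyl-9-BBN reagents to alkyl aryl ketones. No ring is closed and no stereocentre is created. The selectivity needed is ketone formation over direct aryl–alkyl coupling, and it should be secured because the electron-rich arylpalladium bearing an ortho methoxy group inserts CO faster than it undergoes the slow, base-dependent transmetalation with the alkylborane under a CO atmosphere. The site of the carbonyl is fixed by the iodine at C1, and the mild base leaves both benzyl ethers, the methyl ether and the doubly benzylic C7 methylene untouched.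

Step 8
Reactants: 13 1-{4-(benzyloxy)-3-[2-(benzyloxy)benzyl]-2-methoxyphenyl}-3-phenylpropan-1-one
Product: 14 1-[4-hydroxy-3-(2-hydroxybenzyl)-2-methoxyphenyl]-3-phenylpropan-1-one
Conditions: H2 (1 atm), Pd/C (10 wt %), EtOAc, 20 °C, stopped after uptake of two equivalents of H2
Reagents that add atoms: none
Why: Catalytic hydrogenolysis cleaves both benzyl aryl ethers, while the aryl ketone (deactivated by its para oxygen and ortho methoxy group) and the diarylmethane should not be reduced at 1 atm in a neutral solvent.

Compound list
1 | 2,6-dihydroxybenzaldehyde | O=Cc1c(O)cccc1O | starting material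
2 | 2-(benzyloxy)-6-hydroxybenzaldehyde | O=Cc1c(O)cccc1OCc1ccccc1 | intermediate
3 | 6-(benzyloxy)-2-hydroxy-3-iodobenzaldehyde | O=Cc1c(O)c(I)ccc1OCc1ccccc1 | intermediate
4 | 6-(benzyloxy)-3-iodo-2-methoxybenzaldehyde | COc1c(I)ccc(OCc2ccccc2)c1C=O | intermediate
5 | 1-(benzyloxy)-2-bromobenzene | Brc1ccccc1OCc1ccccc1 | starting material
6 | [2-(benzyloxy)phenyl]magnesium bromide | Br[Mg]c1ccccc1OCc1ccccc1 | intermediate (not isolated)
7 | rac-[6-(benzyloxy)-3-iodo-2-methoxyphenyl][2-(benzyloxy)phenyl]methanol (racemic, one stereocentre) | COc1c(I)ccc(OCc2ccccc2)c1C(O)c1ccccc1OCc1ccccc1 | intermediate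
8 | 1-(benzyloxy)-2-[2-(benzyloxy)benzyl]-4-iodo-3-methoxybenzene | COc1c(I)ccc(OCc2ccccc2)c1Cc1ccccc1OCc1ccccc1 | intermediate
9 | styrene | C=Cc1ccccc1 | starting material
10 | 9-borabicyclo[3.3.1]nonane | B1C2CCCC1CCC2 | starting material
11 | 9-(2-phenylethyl)-9-borabicyclo[3.3.1]nonane | C(Cc1ccccc1)B1C2CCCC1CCC2 | intermediate
12 | carbon monoxide | [C-]#[O+] | starting material
13 | 1-{4-(benzyloxy)-3-[2-(benzyloxy)benzyl]-2-methoxyphenyl}-3-phenylpropan-1-one | COc1c(C(=O)CCc2ccccc2)ccc(OCc2ccccc2)c1Cc1ccccc1OCc1ccccc1 | intermediate
14 | 1-[4-hydroxy-3-(2-hydroxybenzyl)-2-methoxyphenyl]-3-phenylpropan-1-one (no stereocentre) | COc1c(C(=O)CCc2ccccc2)ccc(O)c1Cc1ccccc1O | target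

Total step count: 8
Longest linear sequence: 7 steps (steps 1, 2, 3, 4, 5, 7 and 8; step 6 is a one-step side branch)

Steps most likely to fail

Step 7. The alkyl group may be transferred to the arylpalladium before CO has inserted, giving direct aryl–alkyl coupling, or the catalyst may stall under CO with the ortho-substituted iodide. The fallback sets out from 8 and returns at 13 by a Weinreb ketone synthesis. Iodine–magnesium exchange with iPrMgCl·LiCl in THF at −20 °C should give {4-(benzyloxy)-3-[2-(benzyloxy)benzyl]-2-methoxyphenyl}magnesium chloride F1. Addition of N-methoxy-N-methyl-3-phenylpropanamide should give the chelated tetrahedral adduct, chloromagnesium 1-{4-(benzyloxy)-3-[2-(benzyloxy)benzyl]-2-methoxyphenyl}-1-[methoxy(methyl)amino]-3-phenylpropan-1-olate F2. This adduct does not collapse until the quench with dilute aqueous HCl, which should release ketone 13 without over-addition.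

Step 2. Iodine may divide between the two activated ring positions (ortho to OH and para to OBn, against para to OH and ortho to OBn), or a second iodine may enter. The fallback sets out from 2 and returns at 3 by masking the phenol so that the benzyl ether alone directs. Acetylation with Ac2O and pyridine should give 3-(benzyloxy)-2-formylphenyl acetate F3. Iodination with N-iodosuccinimide and CF3CO2H in MeCN should then go para to the benzyloxy group, the acetoxy group being only a weak director, to give 3-(benzyloxy)-2-formyl-6-iodophenyl acetate F4. Methanolysis with catalytic K2CO3 in MeOH at 0 °C should give 3.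

Step 5. The benzhydryl cation may be captured by an electron-rich ring of a second molecule (Friedel–Crafts oligomerisation), or iodine may be lost by ipso-protonation before hydride transfer. The fallback sets out from 4 and returns at 8 without passing through carbinol 7 or any acid. Reduction with NaBH4 in MeOH should give [6-(benzyloxy)-3-iodo-2-methoxyphenyl]methanol F5. Treatment with MsCl and Et3N in CH2Cl2 at 0 °C should give 1-(benzyloxy)-2-(chloromethyl)-4-iodo-3-methoxybenzene F6. Coupling of F6 with the Grignard reagent 6 under Li2CuCl4 catalysis in THF at −20 to 0 °C should give 8, the aryl iodide being inert to the copper-catalysed substitution at this temperature.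

Further compounds
F1 | step 7 | {4-(benzyloxy)-3-[2-(benzyloxy)benzyl]-2-methoxyphenyl}magnesium chloride | COc1c([Mg]Cl)ccc(OCc2ccccc2)c1Cc1ccccc1OCc1ccccc1
F2 | step 7 | chloromagnesium 1-{4-(benzyloxy)-3-[2-(benzyloxy)benzyl]-2-methoxyphenyl}-1-[methoxy(methyl)amino]-3-phenylpropan-1-olate (racemic) | COc1c(C(O[Mg]Cl)(CCc2ccccc2)N(C)OC)ccc(OCc2ccccc2)c1Cc1ccccc1OCc1ccccc1
F3 | step 2 | 3-(benzyloxy)-2-formylphenyl acetate | CC(=O)Oc1cccc(OCc2ccccc2)c1C=O
F4 | step 2 | 3-(benzyloxy)-2-formyl-6-iodophenyl acetate | CC(=O)Oc1c(I)ccc(OCc2ccccc2)c1C=O
F5 | step 5 | [6-(benzyloxy)-3-iodo-2-methoxyphenyl]methanol | COc1c(I)ccc(OCc2ccccc2)c1CO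
F6 | step 5 | 1-(benzyloxy)-2-(chloromethyl)-4-iodo-3-methoxybenzene | COc1c(I)ccc(OCc2ccccc2)c1CCl
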